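**Plan**

1. Target 15 is methyl (2Z,6E)-9-[(2R)-7-hydroxy-2,5-dimethylchroman-2-yl]-2,6-dimethylnona-2,6-dienoate. Retrosynthesis: O7 is silylated and a C3=C4 double bond is added; the pyran ring is then cut at O1–C2 and C4–C4a into orcinol mono-TIPS ether and a C16 trienal ester. The enoate C=C is cut next (Z-selective olefination), leaving a C12 hydroxy aldehyde from (2E,6E)-farnesol.
2. Enabling feature: in the resorcinol ring, O1–C8a=C4a is an enol unit whose carbon end C4a is also para to the C7 oxygen, and C4, C3, C2 of the pyran ring map onto the C=O, α and β carbons of a β,β-disubstituted enal. Condensation gives the 1-oxatriene O1=C8a–C4a=C4–C3=C2 (an ortho-quinone methide), which closes to the pyran ring by oxa-6π electrocyclisation.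
3. Forward: the chain is made first (terminal olefin of farnesol cleaved, (Z)-enoate added, allylic alcohol oxidised to the enal). One operation then joins chain and arene and builds the only new ring. The helper C3=C4 bond is removed with diimide and the silyl ether is cleaved last.
4. Stereochemistry: C2 (R) is set in the annulation by a chiral Brønsted acid acting on a common planar intermediate (enantioconvergent). 6E is carried from farnesol; 2Z comes from the Still–Gennari olefination.

Key step: step 7

Remark: the sense of induction of the chiral acid in step 7 cannot be predicted with confidence; the catalyst enantiomer that gives the (R)-chromene is chosen by trial. (2E,6E)-Farnesol, orcinol and phosphonate 6 are taken as commercial.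

**Route**

Step 1
Reactants: 1 (2E,6E)-farnesol
Product: 2 (2E,6E)-farnesyl acetate
Conditions: Ac2O, pyridine, DMAP (cat.), CH2Cl2, 0 °C to rt
Reagents that add atoms: acetic anhydride, CC(=O)OC(C)=O
Why: O-acylation (nucleophilic acyl substitution); the allylic acetate lowers the nucleophilicity of the 2,3-olefin so that the next step should favour the distal olefin.

Step 2
Reactants: 2 (2E,6E)-farnesyl acetate
Product: 4 rac-(2E,6E)-10,11-epoxyfarnesol, via bromohydrin acetate 3 (not isolated)
Conditions: NBS, THF/H2O, 0 °C; then K2CO3, MeOH, rt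
Reagents that add atoms: water, O (epoxide oxygen); N-bromosuccinimide, O=C1CCC(=O)N1Br (its bromine is in 3 only and leaves again on ring closure)
Why: Terminal-selective bromohydrin formation of a polyprenyl chain in aqueous THF (Markovnikov attack of water at C11), followed by intramolecular Williamson-type epoxide closure with concurrent methanolysis of the acetate; the epoxide stereocentre is racemic and is destroyed in step 3.

Step 3
Reactants: 4 rac-(2E,6E)-10,11-epoxyfarnesol
Product: 5 (4E,8E)-10-hydroxy-4,8-dimethyldeca-4,8-dienal
Conditions: H5IO6, THF/H2O, 0 °C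
Reagents that add atoms: none
Why: Periodic acid opens the epoxide to the vicinal diol and cleaves it in the same flask (Malaprade-type glycol cleavage), releasing acetone and leaving both trisubstituted olefins and the allylic alcohol untouched.

Step 4
Reactants: 5 (4E,8E)-10-hydroxy-4,8-dimethyldeca-4,8-dienal; 6 methyl 2-[bis(2,2,2-trifluoroethoxy)phosphoryl]propanoate
Product: 7 methyl (2Z,6E,10E)-12-hydroxy-2,6,10-trimethyldodeca-2,6,10-trienoate
Conditions: 6, KHMDS, 18-crown-6, THF, −78 °C; then 5
Reagents that add atoms: none
Why: Still–Gennari olefination: the electron-poor bis(trifluoroethyl) phosphonate under dissociating conditions eliminates quickly from the kinetic adduct and should give the (Z)-2-methyl enoate, and the preformed stabilised anion is too weak a base to deprotonate the free primary alcohol.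

Step 5
Reactants: 7 methyl (2Z,6E,10E)-12-hydroxy-2,6,10-trimethyldodeca-2,6,10-trienoate
Product: 8 methyl (2Z,6E,10E)-2,6,10-trimethyl-12-oxododeca-2,6,10-trienoate
Conditions: activated MnO2, CH2Cl2, rt
Reagents that add atoms: none
Why: Selective allylic alcohol oxidation with MnO2 should give the (10E)-enal without touching the enoate or the isolated olefin.

Step 6
Reactants: 9 orcinol (5-methylbenzene-1,3-diol)
Product: 10 3-methyl-5-[(triisopropylsilyl)oxy]phenol
Conditions: TIPSCl (1 equiv), imidazole, DMF, 0 °C to rt, 9 in excess
Reagents that add atoms: triisopropylsilyl chloride, CC(C)[Si](Cl)(C(C)C)C(C)C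
Why: Statistical mono-O-silylation of a symmetrical diol (silyl ether formation), with excess diol suppressing the bis-ether; the bulky silyloxy group later directs the annulation to the carbon para to it.

Step 7
Reactants: 8 methyl (2Z,6E,10E)-2,6,10-trimethyl-12-oxododeca-2,6,10-trienoate; 10 3-methyl-5-[(triisopropylsilyl)oxy]phenol
Product: 13 methyl (2Z,6E)-9-[(2R)-2,5-dimethyl-7-(triisopropylsilyloxy)-2H-chromen-2-yl]-2,6-dimethylnona-2,6-dienoate, via carbinol 11 (not isolated), via ortho-quinone methide 12 (not isolated)
Conditions: 3,3′-bis(2,4,6-triisopropylphenyl)-H8-BINOL N-triflylphosphoramide (10 mol%, using the enantiomer that delivers (R)-13), 5 Å MS, toluene, −40 to 0 °C, dark; Et3N quench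
Reagents that add atoms: none
Why: Proposed new method: the bifunctional chiral N-triflylphosphoramide hydrogen-bonds the phenol OH of 10 and protonates the formyl group of 8, so that C2 of 10 (between OH and CH3, para to the silyloxy group) adds 1,2 to the aldehyde (ortho Friedel–Crafts hydroxyalkylation, forming C4–C4a) to give racemic carbinol 11, which the same acid ionises with loss of water to the ortho-quinone methide / hydroxyaryl allyl cation 12, held as a contact ion pair with the chiral anion. The pyran ring then closes by oxa-6π electrocyclisation of the 1-oxatriene O1=C8a–C4a=C4–C3=C2 (equivalently a 6-endo attack of the phenolic oxygen on the allyl terminus), forming O1–C2. The closest known reaction types are the racemic amine- or acid-mediated formal [3+3] chromene annulation of resorcinols with β,β-disubstituted enals and the chiral N-triflylphosphoramide-catalysed cyclisation of racemic ortho-hydroxyaryl allylic alcohols to 2H-chromenes through chiral contact ion pairs. The C2 stereocentre is controlled by the catalyst: both enantiomers of 11 funnel into the same planar intermediate 12 (stereoablative, enantioconvergent), and the anion, still hydrogen-bonded to the phenolic O–H, shields one face of C2 during closure. The step needs ortho-regioselectivity for C2 of 10 over C6 and C4, secured by OH-directed delivery, para-activation by the silyloxy group and the bulk of the TIPS group beside C6; it also needs chemoselectivity over carbonyl-ene or cation-olefin cyclisation of the chain, secured by the (10E)-enal geometry, the low temperature and the much higher nucleophilicity of the phenol.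

Step 8
Reactants: 13 methyl (2Z,6E)-9-[(2R)-2,5-dimethyl-7-(triisopropylsilyloxy)-2H-chromen-2-yl]-2,6-dimethylnona-2,6-dienoate
Product: 14 methyl (2Z,6E)-9-[(2R)-2,5-dimethyl-7-(triisopropylsilyloxy)chroman-2-yl]-2,6-dimethylnona-2,6-dienoate
Conditions: 2-nitrobenzenesulfonyl hydrazide (excess, in portions), Et3N, CH2Cl2, rt
Reagents that add atoms: none
Why: Diimide reduction (concerted syn transfer of H2) is very sensitive to olefin substitution, so the cis-disubstituted styrene-type C3=C4 bond should be saturated while the two trisubstituted olefins survive, and no bond to C2 is broken.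

Step 9
Reactants: 14 methyl (2Z,6E)-9-[(2R)-2,5-dimethyl-7-(triisopropylsilyloxy)chroman-2-yl]-2,6-dimethylnona-2,6-dienoate
Product: 15 methyl (2Z,6E)-9-[(2R)-7-hydroxy-2,5-dimethylchroman-2-yl]-2,6-dimethylnona-2,6-dienoate
Conditions: TBAF, AcOH, THF, 0 °C
Reagents that add atoms: none
Why: Fluoride-mediated desilylation of the aryl silyl ether under buffered conditions should leave the methyl ester, the (Z)-enoate geometry and the C2 stereocentre untouched.

**Compound list**

1 | (2E,6E)-farnesol | CC(C)=CCC/C(C)=C/CC/C(C)=C/CO | starting material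
2 | (2E,6E)-farnesyl acetate | CC(C)=CCC/C(C)=C/CC/C(C)=C/COC(C)=O | intermediate
3 | rac-(2E,6E)-10-bromo-11-hydroxy-3,7,11-trimethyldodeca-2,6-dien-1-yl acetate (bromohydrin acetate) | CC(C)(O)C(Br)CC/C(C)=C/CC/C(C)=C/COC(C)=O | intermediate
4 | rac-(2E,6E)-10,11-epoxyfarnesol, i.e. (2E,6E)-9-(3,3-dimethyloxiran-2-yl)-3,7-dimethylnona-2,6-dien-1-ol | CC1(C)OC1CC/C(C)=C/CC/C(C)=C/CO | intermediate
5 | (4E,8E)-10-hydroxy-4,8-dimethyldeca-4,8-dienal | O=CCC/C(C)=C/CC/C(C)=C/CO | intermediate
6 | methyl 2-[bis(2,2,2-trifluoroethoxy)phosphoryl]propanoate | COC(=O)C(C)P(=O)(OCC(F)(F)F)OCC(F)(F)F | starting material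
7 | methyl (2Z,6E,10E)-12-hydroxy-2,6,10-trimethyldodeca-2,6,10-trienoate | COC(=O)/C(C)=C\CC/C(C)=C/CC/C(C)=C/CO | intermediate
8 | methyl (2Z,6E,10E)-2,6,10-trimethyl-12-oxododeca-2,6,10-trienoate | COC(=O)/C(C)=C\CC/C(C)=C/CC/C(C)=C/C=O | intermediate
9 | orcinol (5-methylbenzene-1,3-diol) | Cc1cc(O)cc(O)c1 | starting material
10 | 3-methyl-5-[(triisopropylsilyl)oxy]phenol | Cc1cc(O)cc(O[Si](C(C)C)(C(C)C)C(C)C)c1 | intermediate
11 | rac-methyl (2Z,6E,10E)-12-hydroxy-12-[2-hydroxy-6-methyl-4-(triisopropylsilyloxy)phenyl]-2,6,10-trimethyldodeca-2,6,10-trienoate (carbinol) | COC(=O)/C(C)=C\CC/C(C)=C/CC/C(C)=C/C(O)c1c(C)cc(O[Si](C(C)C)(C(C)C)C(C)C)cc1O | intermediate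
12 | methyl (2Z,6E,10E)-2,6,10-trimethyl-12-[2-methyl-6-oxo-4-(triisopropylsilyloxy)cyclohexa-2,4-dien-1-ylidene]dodeca-2,6,10-trienoate (ortho-quinone methide, vinyl group cis to C=O) | COC(=O)/C(C)=C\CC/C(C)=C/CC/C(C)=C/C=C1/C(C)=CC(O[Si](C(C)C)(C(C)C)C(C)C)=CC1=O | intermediate
13 | methyl (2Z,6E)-9-[(2R)-2,5-dimethyl-7-(triisopropylsilyloxy)-2H-chromen-2-yl]-2,6-dimethylnona-2,6-dienoate | COC(=O)/C(C)=C\CC/C(C)=C/CC[C@]1(C)C=Cc2c(C)cc(O[Si](C(C)C)(C(C)C)C(C)C)cc2O1 | intermediate
14 | methyl (2Z,6E)-9-[(2R)-2,5-dimethyl-7-(triisopropylsilyloxy)chroman-2-yl]-2,6-dimethylnona-2,6-dienoate | COC(=O)/C(C)=C\CC/C(C)=C/CC[C@]1(C)CCc2c(C)cc(O[Si](C(C)C)(C(C)C)C(C)C)cc2O1 | intermediate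
15 | methyl (2Z,6E)-9-[(2R)-7-hydroxy-2,5-dimethylchroman-2-yl]-2,6-dimethylnona-2,6-dienoate | COC(=O)/C(C)=C\CC/C(C)=C/CC[C@]1(C)CCc2c(C)cc(O)cc2O1 | target

**Count**

Total steps: 9. Longest linear sequence: 8 steps (1, 2, 3, 4, 5, 7, 8, 9); step 6 is the one-step side branch.

**Steps most likely to fail**

1. Step 7 (Proposed new method). Possible failures as processes: ring closure through an uncatalysed or reversible pathway with loss of enantiocontrol, attack of the arene at the wrong ortho carbon, or acid-triggered cyclisation of the polyene chain. The fallback uses known chemistry, sets out from 7 and 10 and returns to the route at 13. Alcohol 7 is converted with methyl chloroformate and pyridine into the allylic methyl carbonate F1. Pd(0) with the DACH-phenyl bis(2-diphenylphosphinobenzamide) ligand (Tsuji–Trost asymmetric O-allylation of a phenol at the more substituted allyl terminus, ligand antipode chosen for the R ether) joins F1 and 10 to the tertiary aryl allyl ether F2, which already carries the C2 stereocentre. 9-BBN hydroboration of the monosubstituted vinyl group with NaBO3 oxidation gives the primary alcohol F3, and Dess–Martin oxidation gives the aldehyde F4. Brief acid treatment (TsOH cat., CH2Cl2) closes the ring by intramolecular Friedel–Crafts hydroxyalkylation para to the silyloxy group and dehydrates to 13.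

2. Step 8. Possible failures: reduction of the trisubstituted olefins alongside the ring olefin, or stalling at the hindered ring olefin next to the quaternary carbon. The fallback sets out from 13 and returns at 14 by ionic hydrogenation (Et3SiH, TFA, CH2Cl2, −40 °C). This is a polar proton-then-hydride transfer that should select the ring olefin because protonation at C3 gives a C4 benzylic cation stabilised by the ortho O1 and the para silyloxy oxygen. No new compound is made (F0).

3. Step 4. Possible failures: erosion of Z-selectivity, or consumption of base by the free hydroxyl with incomplete olefination. The fallback sets out from 5 and returns at 7. A Stork–Zhao-type Wittig reaction with (1-iodoethyl)triphenylphosphonium iodide and NaHMDS (one extra equivalent for the hydroxyl) gives (2E,6E,10Z)-11-iodo-3,7-dimethyldodeca-2,6,10-trien-1-ol F5. Pd-catalysed methoxycarbonylation (CO, MeOH, Et3N) then replaces iodine with retention of olefin geometry to give 7.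

**Further compounds**

F1 | step 7 | methyl (2Z,6E,10E)-12-[(methoxycarbonyl)oxy]-2,6,10-trimethyldodeca-2,6,10-trienoate | COC(=O)/C(C)=C\CC/C(C)=C/CC/C(C)=C/COC(=O)OC
F2 | step 7 | methyl (2Z,6E,10R)-2,6,10-trimethyl-10-[3-methyl-5-(triisopropylsilyloxy)phenoxy]dodeca-2,6,11-trienoate | COC(=O)/C(C)=C\CC/C(C)=C/CC[C@](C)(C=C)Oc1cc(C)cc(O[Si](C(C)C)(C(C)C)C(C)C)c1
F3 | step 7 | methyl (2Z,6E,10R)-12-hydroxy-2,6,10-trimethyl-10-[3-methyl-5-(triisopropylsilyloxy)phenoxy]dodeca-2,6-dienoate | COC(=O)/C(C)=C\CC/C(C)=C/CC[C@](C)(CCO)Oc1cc(C)cc(O[Si](C(C)C)(C(C)C)C(C)C)c1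
F4 | step 7 | methyl (2Z,6E,10R)-2,6,10-trimethyl-10-[3-methyl-5-(triisopropylsilyloxy)phenoxy]-12-oxododeca-2,6-dienoate | COC(=O)/C(C)=C\CC/C(C)=C/CC[C@](C)(CC=O)Oc1cc(C)cc(O[Si](C(C)C)(C(C)C)C(C)C)c1
F0 | step 8 | none | none
F5 | step 4 | (2E,6E,10Z)-11-iodo-3,7-dimethyldodeca-2,6,10-trien-1-ol | C/C(I)=C/CC/C(C)=C/CC/C(C)=C/CO
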